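**Plan**

1. Retrosynthesis: the acid is taken back to the C17 enal, the C7=C8 bond to loss of ethanol from a 7-ethoxy aldehyde, and the 5α-H to hydrogenation of a C5=C6 alkene. Ring B is then cut at C7–C8 and C9–C10 in one [4+2] disconnection.
2. Enabling feature: ring B is a cyclohexene with the carboxyl carbon C17 on C8 of the C7=C8 bond and the side-chain methine C9 bonded to the quaternary ring-fusion carbon C10. Its six atoms therefore split into the diene unit C7=C6–C5=C10 built on the gem-dimethyl ring A and the two-carbon unit C8=C9 of an (E)-enal that already carries C17 and the whole C11–C16 chain.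
3. Forward: ring A is bought as 2,2,6-trimethylcyclohexanone and made into an (E)-1-ethoxydiene (enol triflate, Suzuki–Miyaura coupling). The side chain comes from (S)-citronellol by acetylation and cross-metathesis. The two halves are joined as ring B forms; then C5=C6 is saturated, ethanol is eliminated and the aldehyde is oxidised.
4. Helper: the ethoxy group on C7 makes C10 the nucleophilic diene end (fixing the regiochemistry) and leaves again as ethanol to give the C7=C8 bond.
5. Stereochemistry: C13 from (S)-citronellol; C9 from the chiral amine catalyst; C10 relative to C9 from the endo transition state; C5 from hydrogenation on the face opposite the axial methyl groups on C4 and C10.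

Key step: step 5

Remark: labdane numbering is used (decalin C1–C10, side chain C11–C16, C17 on C8, C20 the methyl on C10); β is the face of C20.

**Step 1**
Reactants: 1 (S)-citronellol
Product: 2 (S)-citronellyl acetate
Conditions: Ac2O, pyridine, DMAP (cat.), CH2Cl2, 0 °C to rt
Reagents that add atoms: acetic anhydride, CC(=O)OC(C)=O
Why: Nucleophile-catalysed O-acylation of the primary alcohol installs the acetate of the target, which is carried to the end, and does not involve the C13 centre.

**Step 2**
Reactants: 2 (S)-citronellyl acetate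
Product: 3 (3S,6E)-3-methyl-8-oxooct-6-en-1-yl acetate
Conditions: (E)-crotonaldehyde (excess), second-generation Hoveyda–Grubbs catalyst [RuCl2(H2IMes)(=CH-C6H4-2-OiPr)] (5 mol %), CH2Cl2, 40 °C
Reagents that add atoms: (E)-crotonaldehyde, C/C=C/C=O
Why: Olefin cross-metathesis exchanges the isopropylidene end of the prenyl-type alkene for CH–CHO and should give the E enal under thermodynamic control, with the remote stereocentre untouched.

**Step 3**
Reactants: 4 2,2,6-trimethylcyclohexan-1-one
Product: 6 2,6,6-trimethylcyclohex-1-en-1-yl trifluoromethanesulfonate, via lithium 2,6,6-trimethylcyclohex-1-en-1-olate 5 (not isolated)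
Conditions: LDA (commercial solution), THF, −78 to 0 °C; then PhNTf2, −78 °C to rt
Reagents that add atoms: N-phenylbis(trifluoromethanesulfonimide), O=S(=O)(N(c1ccccc1)S(=O)(=O)C(F)(F)F)C(F)(F)F
Why: The ketone has a single α-hydrogen, so deprotonation gives one enolate, which PhNTf2 sulfonylates on oxygen (enol triflate formation), and no stereocentre remains.

**Step 4**
Reactants: 6 2,6,6-trimethylcyclohex-1-en-1-yl trifluoromethanesulfonate; 7 (E)-2-(2-ethoxyethenyl)-4,4,5,5-tetramethyl-1,3,2-dioxaborolane
Product: 8 2-[(E)-2-ethoxyethenyl]-1,3,3-trimethylcyclohex-1-ene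
Conditions: Pd(PPh3)4 (5 mol %), K3PO4, 1,4-dioxane/H2O, 80 °C; purification on Et3N-treated silica
Reagents that add atoms: none
Why: Suzuki–Miyaura coupling of an alkenyl triflate with an alkenylboronate proceeds with retention, so the E geometry of 7 is carried into the 1-ethoxydiene, and the basic medium protects the enol ether.

**Step 5**
Reactants: 3 (3S,6E)-3-methyl-8-oxooct-6-en-1-yl acetate; 8 2-[(E)-2-ethoxyethenyl]-1,3,3-trimethylcyclohex-1-ene
Product: 10 (13S)-15-acetoxy-7α-ethoxylabd-5-en-17-al, via enal iminium trifluoroacetate 9 (not isolated)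
Conditions: (2R,5R)-5-benzyl-2-tert-butyl-3-methylimidazolidin-4-one·CF3CO2H (20 mol %), 8 (1.5 equiv), CH2Cl2, −20 to 0 °C
Reagents that add atoms: none
Why: Proposed new method: the ammonium salt condenses with 3 to the (E)-iminium ion 9; the C10 end of diene 8, made nucleophilic by the ethoxy group on C7, bonds to C9 of 9, the C8 enamine carbon closes onto the C7 oxocarbenium carbon, and hydrolysis releases 10 and the amine. The closest known reaction type is the imidazolidinone-catalysed Diels–Alder reaction of enals with 1-acetoxybutadiene, supported by the iminium-catalysed Mukaiyama–Michael addition of 5-alkyl-2-silyloxyfurans, which joins a fully substituted carbon to C-β of an enal; new here is the fully substituted terminus of a 1-alkoxydiene. Ring B closes by an endo [4+2] cycloaddition, concerted but asynchronous with the C9–C10 bond in advance (at the stepwise limit a 6-(enolexo)-exo-trig attack of C8 on C7). C9 is set by the catalyst, whose benzyl group should screen the Re face of C9 so that the diene adds to the Si face (the (2S,5S) antipode is known to send carbon nucleophiles to the Re face of C-β of (E)-enals); C10 follows from the endo transition state, which keeps the side chain exo and hence cis to the inward methyl group C20; C7 and C8 follow from the E geometry of both partners and are erased in step 7. The step needs ortho regioselectivity (C7 to C8, C10 to C9), endo selectivity and face selectivity; the C7 ethoxy donor, the iminium group and the catalyst secure them in that order, and the remote C13 centre cannot interfere.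

**Step 6**
Reactants: 10 (13S)-15-acetoxy-7α-ethoxylabd-5-en-17-al
Product: 11 (13S)-15-acetoxy-7α-ethoxy-5α-labdan-17-al
Conditions: H2 (4 atm), 5% Rh/Al2O3, EtOAc, rt
Reagents that add atoms: none
Why: In this heterogeneous syn-hydrogenation the β face of C5=C6 is closed by the syn-axial methyl groups on C4 and C10 while the α face carries the oxygen functions on C7 and C8 that can hold the substrate on the metal, so hydrogen should add from the α face and set C5 as the 5α-H trans ring fusion; rhodium is chosen because it causes little double-bond migration or allylic C–O hydrogenolysis and leaves the aldehyde alone.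

**Step 7**
Reactants: 11 (13S)-15-acetoxy-7α-ethoxy-5α-labdan-17-al
Product: 12 (13S)-15-acetoxylabd-7-en-17-al
Conditions: DBU, toluene, 60 °C
Reagents that add atoms: none
Why: E1cB β-elimination of ethanol from the β-alkoxy aldehyde (axial 7α-ethoxy anti-periplanar to axial 8β-H) can only give the conjugated C7=C8 enal, and C9, which the carbonyl group does not activate, keeps its configuration.

**Step 8**
Reactants: 12 (13S)-15-acetoxylabd-7-en-17-al
Product: 13 (13S)-15-acetoxylabd-7-en-17-oic acid
Conditions: NaClO2, NaH2PO4, 2-methylbut-2-ene, t-BuOH/H2O, 0 °C to rt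
Reagents that add atoms: sodium chlorite, [Na+].[O-]Cl=O
Why: Pinnick oxidation converts the enal into the acid under buffered conditions that leave the acetate, the trisubstituted alkene and all stereocentres untouched, with 2-methylbut-2-ene trapping the hypochlorous acid formed.

**Compound list**

1 | (S)-citronellol, (3S)-3,7-dimethyloct-6-en-1-ol | OCC[C@@H](C)CCC=C(C)C | starting material
2 | (S)-citronellyl acetate, (3S)-3,7-dimethyloct-6-en-1-yl acetate | CC(=O)OCC[C@@H](C)CCC=C(C)C | intermediate
3 | (3S,6E)-3-methyl-8-oxooct-6-en-1-yl acetate | CC(=O)OCC[C@@H](C)CC/C=C/C=O | intermediate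
4 | 2,2,6-trimethylcyclohexan-1-one (racemic) | CC1CCCC(C)(C)C1=O | starting material
5 | lithium 2,6,6-trimethylcyclohex-1-en-1-olate | CC1=C([O-])C(C)(C)CCC1.[Li+] | intermediate
6 | 2,6,6-trimethylcyclohex-1-en-1-yl trifluoromethanesulfonate | CC1=C(OS(=O)(=O)C(F)(F)F)C(C)(C)CCC1 | intermediate
7 | (E)-2-(2-ethoxyethenyl)-4,4,5,5-tetramethyl-1,3,2-dioxaborolane | CCO/C=C/B1OC(C)(C)C(C)(C)O1 | starting material
8 | 2-[(E)-2-ethoxyethenyl]-1,3,3-trimethylcyclohex-1-ene | CCO/C=C/C1=C(C)CCCC1(C)C | intermediate
9 | (E)-iminium ion from 3 and (2R,5R)-5-benzyl-2-tert-butyl-3-methylimidazolidin-4-one, as trifluoroacetate | CC(=O)OCC[C@@H](C)CC/C=C/C=[N+]1/[C@@H](C(C)(C)C)N(C)C(=O)[C@H]1Cc2ccccc2.[O-]C(=O)C(F)(F)F | intermediate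
10 | (13S)-15-acetoxy-7α-ethoxylabd-5-en-17-al (7-OEt and 17-CHO both α, 8β-H, side chain on C9 β, 10β-methyl) | CC(=O)OCC[C@@H](C)CC[C@H]1[C@H](C=O)[C@H](OCC)C=C2C(C)(C)CCC[C@]12C | intermediate
11 | (13S)-15-acetoxy-7α-ethoxy-5α-labdan-17-al (trans-decalin, 5α-H, 8β-H, 9α-H) | CC(=O)OCC[C@@H](C)CC[C@H]1[C@H](C=O)[C@H](OCC)C[C@H]2C(C)(C)CCC[C@]12C | intermediate
12 | (13S)-15-acetoxylabd-7-en-17-al (5S,9R,10S,13S) | CC(=O)OCC[C@@H](C)CC[C@H]1C(C=O)=CC[C@H]2C(C)(C)CCC[C@]12C | intermediate
13 | (13S)-15-acetoxylabd-7-en-17-oic acid (5S,9R,10S,13S) | CC(=O)OCC[C@@H](C)CC[C@H]1C(C(=O)O)=CC[C@H]2C(C)(C)CCC[C@]12C | target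

**Count and risks**

Total steps: 8. Longest linear sequence: 6 steps (1 → 2 → 3 → 10 → 11 → 12 → 13, or 4 → 6 → 8 → 10 → 11 → 12 → 13).

Step 5 (proposed new method). The fully substituted C10 terminus of 8 may fail to reach C9 of the iminium ion, so that hydrolysis of the enol ether, attack through C6, or loss of endo and face control takes over. The fallback uses known chemistry, an auxiliary-controlled Lewis-acid Diels–Alder reaction; it sets out from 3 and 8 and comes back at 10. Aldehyde 3 is oxidised (NaClO2, NaH2PO4, 2-methylbut-2-ene) to (S,E)-8-acetoxy-6-methyloct-2-enoic acid F1. This is coupled through its pivalic mixed anhydride (PivCl, Et3N, LiCl, THF) with (R)-4-benzyl-1,3-oxazolidin-2-one to (R)-4-benzyl-3-[(S,E)-8-acetoxy-6-methyloct-2-enoyl]-1,3-oxazolidin-2-one F2. F2 and 8 are combined with Me2AlCl in CH2Cl2 at −78 to −40 °C; the aluminium chelate should expose the Si face of C9, and the much more electrophilic dienophile should overcome the hindered terminus, to give (13S)-15-acetoxy-7α-ethoxylabd-5-en-17-oyl (R)-4-benzyloxazolidin-2-one F3. LiSEt in THF at 0 °C should turn this into S-ethyl (13S)-15-acetoxy-7α-ethoxylabd-5-ene-17-thioate F4, and Et3SiH with 10% Pd/C in acetone (Fukuyama reduction) should give 10.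

Step 6. Migration of the C5=C6 bond towards the ether oxygen, hydrogenolysis of the allylic C7–O bond, or addition of hydrogen from the β face may compete on the metal surface. The fallback is a hydroxyl-directed homogeneous hydrogenation, from 10 back to 11. NaBH4 in MeOH at 0 °C should reduce 10 to (13S)-15-acetoxy-7α-ethoxylabd-5-en-17-ol F5. [Ir(cod)(PCy3)(py)]PF6 under H2 (1 atm) in CH2Cl2 should bind the α-oriented C17 hydroxyl and 7α-ether oxygen and deliver hydrogen to the α face, giving (13S)-15-acetoxy-7α-ethoxy-5α-labdan-17-ol F6. Dess–Martin periodinane (NaHCO3, CH2Cl2) should return aldehyde 11.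

Step 4. Protodeboronation of the alkoxyvinylboronate or hydrolysis of the enol ether may outrun coupling at the hindered triflate. The fallback is an alkynyl ether coupling followed by trans-hydroalumination, from 6 back to 8. Negishi coupling of 6 with ethoxyethynylzinc chloride (from ethoxyacetylene, n-BuLi and ZnCl2; Pd(PPh3)4, THF, rt) should give 2-(ethoxyethynyl)-1,3,3-trimethylcyclohex-1-ene F7. LiAlH4 in THF should then add hydride trans across the ynol ether to give the (E)-enol ether 8.

**Further compounds**

F1 | step 5 | (S,E)-8-acetoxy-6-methyloct-2-enoic acid | CC(=O)OCC[C@@H](C)CC/C=C/C(=O)O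
F2 | step 5 | (R)-4-benzyl-3-[(S,E)-8-acetoxy-6-methyloct-2-enoyl]-1,3-oxazolidin-2-one | CC(=O)OCC[C@@H](C)CC/C=C/C(=O)N1[C@H](Cc2ccccc2)COC1=O
F3 | step 5 | (13S)-15-acetoxy-7α-ethoxylabd-5-en-17-oyl (R)-4-benzyloxazolidin-2-one | CC(=O)OCC[C@@H](C)CC[C@H]1[C@H](C(=O)N3[C@H](Cc4ccccc4)COC3=O)[C@H](OCC)C=C2C(C)(C)CCC[C@]12C
F4 | step 5 | S-ethyl (13S)-15-acetoxy-7α-ethoxylabd-5-ene-17-thioate | CC(=O)OCC[C@@H](C)CC[C@H]1[C@H](C(=O)SCC)[C@H](OCC)C=C2C(C)(C)CCC[C@]12C
F5 | step 6 | (13S)-15-acetoxy-7α-ethoxylabd-5-en-17-ol | CC(=O)OCC[C@@H](C)CC[C@H]1[C@H](CO)[C@H](OCC)C=C2C(C)(C)CCC[C@]12C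
F6 | step 6 | (13S)-15-acetoxy-7α-ethoxy-5α-labdan-17-ol | CC(=O)OCC[C@@H](C)CC[C@H]1[C@H](CO)[C@H](OCC)C[C@H]2C(C)(C)CCC[C@]12C
F7 | step 4 | 2-(ethoxyethynyl)-1,3,3-trimethylcyclohex-1-ene | CCOC#CC1=C(C)CCCC1(C)C
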